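**Strategy.** The route rests on disconnecting the C6–O bond of the butenolide ring (O–C12(=O)–C11=C7–C6) and treating the enol-ether alkene C5=C6 as a plain ring-cis alkene, which leads back to a macrocyclic C5=C6–C7=C11–C12O2H diene acid. One operation, selenolactonisation followed by selenoxide elimination, forms the C6–O bond, closes the butenolide and restores C5=C6. It exploits the placement of the lactone oxygen on C6, one end of the C5=C6 alkene, and the quaternary C4 of the tetrahydrofuran ring, which leaves H6 as the only hydrogen available for elimination. The precursor is the oxygen-bridged cyclodecadiene acid 19, carboxyl cis to C6, with all three hydroxyls silylated.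

Key step: step 14

Atom labels: the tetrahydrofuran ring is O, C1 (CH), C2, C3, C4 (C–CH3); the ten-membered carbocycle runs C4–C5=C6–C7–C8–C9–C10–C1; C8 is the CH–O carbon, C9 the CH2, C10 the C(CH3)–O carbon; C11 is the butenolide carbon that carries C13 (CH2O), C12 the carbonyl carbon.
Remark: with the carboxyl cis to C6, the exocyclic C7=C11 alkene of 18 and 19 is E by the sequence rules, because C8 outranks C6.
Remark: C10 is silylated in the precursor as well, so that no free hydroxyl can attack the seleniranium ion across the ring.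
Assumption: (R)-linalool, furan-3,4-diyldimethanol and (R)-2-methylglycidol are bought in pure form.

Step 1
Reactants: 1 (R)-linalool
Product: 2 (2E,6R)-2,6-dimethylocta-2,7-diene-1,6-diol
Conditions: SeO2 (0.3 equiv), t-BuOOH (3 equiv), CH2Cl2, rt
Reagents that add atoms: tert-butyl hydroperoxide, CC(C)(C)OO
Why: Riley allylic oxidation (ene reaction, then [2,3]-sigmatropic shift) should hydroxylate the (E)-methyl group of the trisubstituted alkene selectively, since the vinyl group has no allylic hydrogen and the carbinol stereocentre is not involved.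

Step 2
Reactants: 2 (2E,6R)-2,6-dimethylocta-2,7-diene-1,6-diol
Product: 4 (2R)-2-[(2S,5R)-5-ethenyl-5-methyloxolan-2-yl]propane-1,2-diol, via epoxy alcohol 3 (not isolated)
Conditions: Ti(OiPr)4 (0.2 equiv), D-(−)-diisopropyl tartrate (0.25 equiv), t-BuOOH, 4 Å MS, CH2Cl2, −25 °C; crude epoxide, CSA (cat.), CH2Cl2, 0 °C → rt
Reagents that add atoms: tert-butyl hydroperoxide, CC(C)(C)OO
Why: Sharpless asymmetric epoxidation with the D-tartrate should give the (2R,3R)-epoxide by reagent control, and 5-exo-tet opening at the CH carbon by the tertiary hydroxyl with inversion then sets C1 (S) while C10 (R) keeps the epoxide oxygen, which amounts to anti addition across the E alkene and puts the vinyl group and the diol side chain cis on the tetrahydrofuran.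

Step 3
Reactants: 4 (2R)-2-[(2S,5R)-5-ethenyl-5-methyloxolan-2-yl]propane-1,2-diol
Product: 6 (2S,5R)-5-ethenyl-5-methyl-2-[(2R)-2-methyloxiran-2-yl]oxolane, via tosylate 5 (not isolated)
Conditions: TsCl (1.05 equiv), Et3N, DMAP (cat.), CH2Cl2, 0 °C; then K2CO3, MeOH, rt
Reagents that add atoms: none
Why: Sulfonylation is selective for the primary hydroxyl and the tertiary alkoxide then closes the epoxide by intramolecular Williamson displacement (3-exo-tet) at C9, so no bond to C10 is broken and its configuration is kept.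

Step 4
Reactants: 7 furan-3,4-diyldimethanol
Product: 8 [4-({[tert-butyl(dimethyl)silyl]oxy}methyl)furan-3-yl]methanol
Conditions: NaH (1.0 equiv), THF, 0 °C → rt; then TBSCl (1.0 equiv)
Reagents that add atoms: tert-butyl(chloro)dimethylsilane, CC(C)(C)[Si](C)(C)Cl
Why: Monodeprotonation of the symmetrical diol and silylation of the monosodium alkoxide should give mainly the mono-silyl ether (monoprotection of a symmetrical diol).

Step 5
Reactants: 8 [4-({[tert-butyl(dimethyl)silyl]oxy}methyl)furan-3-yl]methanol
Product: 9 4-({[tert-butyl(dimethyl)silyl]oxy}methyl)furan-3-carbaldehyde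
Conditions: activated MnO2 (10 equiv), CH2Cl2, rt
Reagents that add atoms: none
Why: Heterogeneous MnO2 oxidation of the furylic alcohol should stop at the aldehyde and leave the silyl ether and the furan ring untouched.

Step 6
Reactants: 9 4-({[tert-butyl(dimethyl)silyl]oxy}methyl)furan-3-carbaldehyde
Product: 10 tert-butyl{[4-(1,3-dithian-2-yl)furan-3-yl]methoxy}dimethylsilane
Conditions: propane-1,3-dithiol (1.1 equiv), Zn(OTf)2 (cat.), CH2Cl2, rt
Reagents that add atoms: propane-1,3-dithiol, SCCCS
Why: Lewis-acid-catalysed dithioacetalisation turns the aldehyde carbon (the future C8) into an acyl-anion equivalent under conditions mild enough for the primary silyl ether.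

Step 7
Reactants: 10 tert-butyl{[4-(1,3-dithian-2-yl)furan-3-yl]methoxy}dimethylsilane; 6 (2S,5R)-5-ethenyl-5-methyl-2-[(2R)-2-methyloxiran-2-yl]oxolane
Product: 12 (2R)-1-{2-[4-({[tert-butyl(dimethyl)silyl]oxy}methyl)furan-3-yl]-1,3-dithian-2-yl}-2-[(2S,5R)-5-ethenyl-5-methyloxolan-2-yl]propan-2-ol, via lithiated dithiane 11 (not isolated)
Conditions: 10, n-BuLi (1.05 equiv), THF, −78 → −30 °C; then 6, DMPU, −30 °C → rt; aq NH4Cl
Reagents that add atoms: none
Why: Corey–Seebach umpolung, in which the 2-aryl-2-lithio-1,3-dithiane opens the 2,2-disubstituted epoxide by SN2 attack at its unsubstituted CH2 and so forms the C8–C9 bond without touching C10.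

Step 8
Reactants: 12 (2R)-1-{2-[4-({[tert-butyl(dimethyl)silyl]oxy}methyl)furan-3-yl]-1,3-dithian-2-yl}-2-[(2S,5R)-5-ethenyl-5-methyloxolan-2-yl]propan-2-ol
Product: 13 (3R)-1-[4-({[tert-butyl(dimethyl)silyl]oxy}methyl)furan-3-yl]-3-[(2S,5R)-5-ethenyl-5-methyloxolan-2-yl]-3-hydroxybutan-1-one
Conditions: MeI (10 equiv), CaCO3, MeCN/H2O (9:1), 45 °C
Reagents that add atoms: water, O
Why: S-Methylation turns the dithiane into a leaving group and hydrolysis of the sulfonium ion releases the C8 ketone (alkylative dithiane hydrolysis) under buffered, non-oxidising conditions that should spare the furan, the vinyl group and the silyl ether.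

Step 9
Reactants: 13 (3R)-1-[4-({[tert-butyl(dimethyl)silyl]oxy}methyl)furan-3-yl]-3-[(2S,5R)-5-ethenyl-5-methyloxolan-2-yl]-3-hydroxybutan-1-one
Product: 14 (1S,3R)-1-[4-({[tert-butyl(dimethyl)silyl]oxy}methyl)furan-3-yl]-3-[(2S,5R)-5-ethenyl-5-methyloxolan-2-yl]butane-1,3-diol
Conditions: RuCl[(S,S)-TsDPEN](p-cymene) (2 mol%), HCO2H/Et3N (5:2), CH2Cl2, rt
Reagents that add atoms: none
Why: Noyori asymmetric transfer hydrogenation of the heteroaryl ketone, in which the (S,S)-diamine ligand directs hydride to the carbonyl face that gives the (S)-carbinol at C8 (furyl in the place of the aryl group of acetophenone), so C8 is set by reagent control and the alkenes are not reduced.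

Step 10
Reactants: 14 (1S,3R)-1-[4-({[tert-butyl(dimethyl)silyl]oxy}methyl)furan-3-yl]-3-[(2S,5R)-5-ethenyl-5-methyloxolan-2-yl]butane-1,3-diol
Product: 15 tert-butyl({4-[(1S,3R)-3-[(2S,5R)-5-ethenyl-5-methyloxolan-2-yl]-1,3-bis(triethylsilyloxy)butyl]furan-3-yl}methoxy)dimethylsilane
Conditions: TESOTf (2.5 equiv), 2,6-lutidine, CH2Cl2, −78 → 0 °C
Reagents that add atoms: triethylsilyl trifluoromethanesulfonate, CC[Si](CC)(CC)OS(=O)(=O)C(F)(F)F
Why: A silyl triflate with a hindered pyridine base silylates both the secondary C8 and the tertiary C10 hydroxyl, so that no free hydroxyl can later compete with the carboxylate for the seleniranium ion.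

Step 11
Reactants: 15 tert-butyl({4-[(1S,3R)-3-[(2S,5R)-5-ethenyl-5-methyloxolan-2-yl]-1,3-bis(triethylsilyloxy)butyl]furan-3-yl}methoxy)dimethylsilane
Product: 17 3-({[tert-butyl(dimethyl)silyl]oxy}methyl)-4-[(1S,3R)-3-[(2S,5R)-5-ethenyl-5-methyloxolan-2-yl]-1,3-bis(triethylsilyloxy)butyl]-5-hydroxyfuran-2(5H)-one (both C6 epimers), via endoperoxide 16 (not isolated)
Conditions: O2, visible light, tetraphenylporphyrin (cat.), i-Pr2NEt (3 equiv), CH2Cl2, −78 °C; then warm to rt
Reagents that add atoms: dioxygen, O=O
Why: [4+2] cycloaddition of singlet oxygen to the furan and Kornblum–DeLaMare fragmentation of the endoperoxide by the hindered amine, which should remove the bridgehead hydrogen at C12 beside the small CH2OTBS group in preference to that at C6 beside the branched C8 substituent, so that C12 becomes the lactone carbonyl and C6 the hemiacetal carbon.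

Step 12
Reactants: 17 3-({[tert-butyl(dimethyl)silyl]oxy}methyl)-4-[(1S,3R)-3-[(2S,5R)-5-ethenyl-5-methyloxolan-2-yl]-1,3-bis(triethylsilyloxy)butyl]-5-hydroxyfuran-2(5H)-one
Product: 18 (2E)-2-({[tert-butyl(dimethyl)silyl]oxy}methyl)-3-[(1S,3R)-3-[(2S,5R)-5-ethenyl-5-methyloxolan-2-yl]-1,3-bis(triethylsilyloxy)butyl]penta-2,4-dienoic acid
Conditions: Ph3PCH3Br (3 equiv), KOtBu (4 equiv), THF, 0 °C; then 17, 0 °C → rt; cold aq KHSO4
Reagents that add atoms: methyltriphenylphosphonium bromide, C[P+](c1ccccc1)(c1ccccc1)c1ccccc1.[Br-]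
Why: Base opens the hydroxybutenolide to the (Z)-4-oxobut-2-enoate and Wittig methylenation of its aldehyde should give the dienoic acid, in which the carboxyl stays cis to the new vinyl group because the C7=C11 geometry is inherited from the ring.

Step 13
Reactants: 18 (2E)-2-({[tert-butyl(dimethyl)silyl]oxy}methyl)-3-[(1S,3R)-3-[(2S,5R)-5-ethenyl-5-methyloxolan-2-yl]-1,3-bis(triethylsilyloxy)butyl]penta-2,4-dienoic acid
Product: 19 macrocyclic diene acid (2E)-2-[(1R,2Z,5S,7R,8S)-1,7-dimethyl-5,7-bis(triethylsilyloxy)-11-oxabicyclo[6.2.1]undec-2-en-4-ylidene]-3-{[tert-butyl(dimethyl)silyl]oxy}propanoic acid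
Conditions: second-generation Grubbs catalyst RuCl2(=CHPh)(H2IMes)(PCy3) (15 mol%), 1,4-benzoquinone (cat.), toluene (1 mM), 80 °C
Reagents that add atoms: none
Why: Ring-closing metathesis of the two vinyl groups with loss of ethene, helped by the cis-2,5-disubstituted tetrahydrofuran and the C7=C11 alkene that hold the chain ends together, should give the ten-membered ring with the cis C5=C6 alkene that this ring size requires, while the tetrasubstituted acrylate alkene is inert to the catalyst.

Step 14
Reactants: 19 macrocyclic diene acid (carboxyl cis to C6; C13–OTBS; C8–OTES; C10–OTES)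
Product: 22 tris-silylated ylidene butenolide (enol lactone O–C6 with C5=C6 restored; C4 cis to C7; C13–OTBS; C8–OTES; C10–OTES), via selenolactone 20 (not isolated), via selenoxide 21 (not isolated)
Conditions: Et3N (1.1 equiv), CH2Cl2, −78 °C; PhSeCl (1.2 equiv), −78 → −20 °C; then pyridine, 30% aq H2O2 (excess), THF, 0 °C → rt
Reagents that add atoms: none
Why: PhSeCl forms a seleniranium ion on C5=C6, the only nucleophilic alkene, and the C12 carboxylate, held cis to C6 by the C7=C11 geometry, opens it at C6 anti to selenium, which makes the C6–O bond and closes the butenolide ring in a 5-exo-trig mode. Oxidation gives the selenoxide, whose syn elimination can only use H6 because C4 is quaternary, so the double bond returns to C5=C6 as the enol lactone. The closest known reaction type is phenylselenolactonisation of unsaturated acids followed by selenoxide elimination to enol lactones. No stereocentre remains from the step: the transient centres C5 and C6 arise by anti addition from either face and are erased by syn elimination, and this stereospecific pair of events returns the ring-cis geometry (C4 cis to C7) from both adducts. The step needs attack at C6 and not 6-endo attack at C5, which the allylic character of C6 and the neopentyl, β-oxygenated character of C5 secure, and it needs the carboxylate to be the only nucleophile and C5=C6 the only reactive alkene, which silylation of all three hydroxyls and the electron-poor, tetrasubstituted C7=C11 alkene secure.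

Step 15
Reactants: 22 tris-silylated ylidene butenolide
Product: 23 triol ylidene butenolide (free C13, C8 and C10 hydroxyls)
Conditions: HF·pyridine, pyridine, THF, 0 °C → rt
Reagents that add atoms: none
Why: Fluoride cleaves the primary TBS ether and the secondary and tertiary TES ethers through pentacoordinate silicon, and the pyridine buffer should protect the enol lactone from acid-promoted addition of the freed C10 hydroxyl.

Step 16
Reactants: 23 triol ylidene butenolide
Product: 24 C13 monoacetate (free C8 and C10 hydroxyls)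
Conditions: Ac2O (1.1 equiv), 2,4,6-collidine, CH2Cl2, −20 → 0 °C
Reagents that add atoms: acetic anhydride, CC(=O)OC(C)=O
Why: Acylation without a nucleophilic catalyst should be kinetically selective for the unhindered primary allylic C13 hydroxyl over the hindered secondary C8 and the tertiary C10 hydroxyl.

Step 17
Reactants: 25 (R)-2-methylglycidol, [(2R)-2-methyloxiran-2-yl]methanol
Product: 26 (2S)-2-methyloxirane-2-carboxylic acid
Conditions: RuCl3·xH2O (2 mol%), NaIO4 (3 equiv), MeCN/EtOAc/H2O, 0 °C → rt
Reagents that add atoms: sodium periodate, [Na+].[O-]I(=O)(=O)=O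
Why: Catalytic RuO4 oxidation of the primary alcohol to the carboxylic acid leaves the epoxide and its quaternary stereocentre untouched, and the descriptor changes from R to S only because the priority order changes.

Step 18
Reactants: 24 C13 monoacetate; 26 (2S)-2-methyloxirane-2-carboxylic acid
Product: 27 CNP0142137.1
Conditions: DCC (1.5 equiv), DMAP (1.0 equiv), CH2Cl2, 0 °C → rt
Reagents that add atoms: none
Why: Steglich esterification (carbodiimide activation and DMAP acyl transfer) should acylate the secondary C8 hydroxyl, the only reactive one left since the tertiary C10 hydroxyl does not react, without affecting the epoxide or any stereocentre.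

**Compound list**

1 | (R)-linalool, (3R)-3,7-dimethylocta-1,6-dien-3-ol | C=C[C@@](O)(C)CCC=C(C)C | starting material
2 | (2E,6R)-2,6-dimethylocta-2,7-diene-1,6-diol | C=C[C@@](O)(C)CC/C=C(\C)CO | intermediate
3 | [(2R,3R)-3-[(3R)-3-hydroxy-3-methylpent-4-en-1-yl]-2-methyloxiran-2-yl]methanol (epoxy alcohol, not isolated) | C=C[C@@](O)(C)CC[C@H]1O[C@]1(C)CO | intermediate
4 | (2R)-2-[(2S,5R)-5-ethenyl-5-methyloxolan-2-yl]propane-1,2-diol (vinyl and diol side chain cis) | C=C[C@@]1(C)CC[C@H](O1)[C@](C)(O)CO | intermediate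
5 | (2R)-2-[(2S,5R)-5-ethenyl-5-methyloxolan-2-yl]-2-hydroxypropyl 4-methylbenzenesulfonate (tosylate, not isolated) | C=C[C@@]1(C)CC[C@H](O1)[C@](C)(O)COS(=O)(=O)c1ccc(C)cc1 | intermediate
6 | (2S,5R)-5-ethenyl-5-methyl-2-[(2R)-2-methyloxiran-2-yl]oxolane | C=C[C@@]1(C)CC[C@H](O1)[C@@]2(C)CO2 | intermediate
7 | furan-3,4-diyldimethanol | OCc1cocc1CO | starting material
8 | [4-({[tert-butyl(dimethyl)silyl]oxy}methyl)furan-3-yl]methanol | CC(C)(C)[Si](C)(C)OCc1cocc1CO | intermediate
9 | 4-({[tert-butyl(dimethyl)silyl]oxy}methyl)furan-3-carbaldehyde | CC(C)(C)[Si](C)(C)OCc1cocc1C=O | intermediate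
10 | tert-butyl{[4-(1,3-dithian-2-yl)furan-3-yl]methoxy}dimethylsilane | CC(C)(C)[Si](C)(C)OCc1cocc1C2SCCCS2 | intermediate
11 | 2-lithio derivative of 10 (lithiated dithiane, not isolated) | CC(C)(C)[Si](C)(C)OCc1cocc1C2([Li])SCCCS2 | intermediate
12 | (2R)-1-{2-[4-({[tert-butyl(dimethyl)silyl]oxy}methyl)furan-3-yl]-1,3-dithian-2-yl}-2-[(2S,5R)-5-ethenyl-5-methyloxolan-2-yl]propan-2-ol | C=C[C@@]1(C)CC[C@H](O1)[C@](C)(O)CC2(SCCCS2)c3cocc3CO[Si](C)(C)C(C)(C)C | intermediate
13 | (3R)-1-[4-({[tert-butyl(dimethyl)silyl]oxy}methyl)furan-3-yl]-3-[(2S,5R)-5-ethenyl-5-methyloxolan-2-yl]-3-hydroxybutan-1-one | C=C[C@@]1(C)CC[C@H](O1)[C@](C)(O)CC(=O)c2cocc2CO[Si](C)(C)C(C)(C)C | intermediate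
14 | (1S,3R)-1-[4-({[tert-butyl(dimethyl)silyl]oxy}methyl)furan-3-yl]-3-[(2S,5R)-5-ethenyl-5-methyloxolan-2-yl]butane-1,3-diol | C=C[C@@]1(C)CC[C@H](O1)[C@](C)(O)C[C@H](O)c2cocc2CO[Si](C)(C)C(C)(C)C | intermediate
15 | tert-butyl({4-[(1S,3R)-3-[(2S,5R)-5-ethenyl-5-methyloxolan-2-yl]-1,3-bis(triethylsilyloxy)butyl]furan-3-yl}methoxy)dimethylsilane | C=C[C@@]1(C)CC[C@H](O1)[C@](C)(O[Si](CC)(CC)CC)C[C@H](O[Si](CC)(CC)CC)c2cocc2CO[Si](C)(C)C(C)(C)C | intermediate
16 | furan 2,5-endoperoxide of 15 (2,3,7-trioxabicyclo[2.2.1]hept-5-ene, not isolated) | C=C[C@@]1(C)CC[C@H](O1)[C@](C)(O[Si](CC)(CC)CC)C[C@H](O[Si](CC)(CC)CC)C2=C(CO[Si](C)(C)C(C)(C)C)C3OOC2O3 | intermediate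
17 | 3-({[tert-butyl(dimethyl)silyl]oxy}methyl)-4-[(1S,3R)-3-[(2S,5R)-5-ethenyl-5-methyloxolan-2-yl]-1,3-bis(triethylsilyloxy)butyl]-5-hydroxyfuran-2(5H)-one (C6 epimers) | C=C[C@@]1(C)CC[C@H](O1)[C@](C)(O[Si](CC)(CC)CC)C[C@H](O[Si](CC)(CC)CC)C2=C(CO[Si](C)(C)C(C)(C)C)C(=O)OC2O | intermediate
18 | (2E)-2-({[tert-butyl(dimethyl)silyl]oxy}methyl)-3-[(1S,3R)-3-[(2S,5R)-5-ethenyl-5-methyloxolan-2-yl]-1,3-bis(triethylsilyloxy)butyl]penta-2,4-dienoic acid | C=C[C@@]1(C)CC[C@H](O1)[C@](C)(O[Si](CC)(CC)CC)C[C@H](O[Si](CC)(CC)CC)/C(C=C)=C(\CO[Si](C)(C)C(C)(C)C)C(O)=O | intermediate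
19 | (2E)-2-[(1R,2Z,5S,7R,8S)-1,7-dimethyl-5,7-bis(triethylsilyloxy)-11-oxabicyclo[6.2.1]undec-2-en-4-ylidene]-3-{[tert-butyl(dimethyl)silyl]oxy}propanoic acid (macrocyclic diene acid, precursor of the key step) | OC(=O)/C(CO[Si](C)(C)C(C)(C)C)=C1\C=C/[C@@]2(C)CC[C@H](O2)[C@](C)(O[Si](CC)(CC)CC)C[C@@H]1O[Si](CC)(CC)CC | intermediate
20 | selenolactone: 6,12-lactone with PhSe on C5, anti to the lactone oxygen (one of the two anti adducts drawn, both converge; not isolated) | CC(C)(C)[Si](C)(C)OCC1=C2[C@@H]([C@@H]([Se]c4ccccc4)[C@@]3(C)CC[C@H](O3)[C@](C)(O[Si](CC)(CC)CC)C[C@@H]2O[Si](CC)(CC)CC)OC1=O | intermediate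
21 | selenoxide of 20 (not isolated) | CC(C)(C)[Si](C)(C)OCC1=C2[C@@H]([C@@H]([Se](=O)c4ccccc4)[C@@]3(C)CC[C@H](O3)[C@](C)(O[Si](CC)(CC)CC)C[C@@H]2O[Si](CC)(CC)CC)OC1=O | intermediate
22 | tris-silylated ylidene butenolide: enol lactone O–C6 with C5=C6 (C4 cis to C7), C13–OTBS, (8S)-OTES, (10R)-OTES (product of the key step) | CC(C)(C)[Si](C)(C)OCC1=C2/C(=C\[C@@]3(C)CC[C@H](O3)[C@](C)(O[Si](CC)(CC)CC)C[C@@H]2O[Si](CC)(CC)CC)OC1=O | intermediate
23 | triol ylidene butenolide (C13–OH, C8–OH, C10–OH free) | OCC1=C2/C(=C\[C@@]3(C)CC[C@H](O3)[C@](C)(O)C[C@@H]2O)OC1=O | intermediate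
24 | C13 monoacetate (C8–OH and C10–OH free) | CC(=O)OCC1=C2/C(=C\[C@@]3(C)CC[C@H](O3)[C@](C)(O)C[C@@H]2O)OC1=O | intermediate
25 | (R)-2-methylglycidol, [(2R)-2-methyloxiran-2-yl]methanol | OC[C@]1(C)CO1 | starting material
26 | (2S)-2-methyloxirane-2-carboxylic acid | OC(=O)[C@]1(C)CO1 | intermediate
27 | CNP0142137.1 | CC(=O)OCC1=C2/C(=C\[C@@]3(C)CC[C@H](O3)[C@](C)(O)C[C@@H]2OC(=O)[C@]2(C)CO2)OC1=O | target

**Step count.** Total: 18 steps. Longest linear sequence: 14 steps from (R)-linalool (steps 1–3, 7–16 and 18). Steps 4–6 and 17 are side branches.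

**Steps most likely to fail**

1. Step 14 (key step). The syn elimination of the selenoxide towards the oxygen-bearing C6 is slower than an ordinary selenoxide elimination. The selenide may revert to the diene acid, or the freed selenenic acid may add back to the new enol-ether alkene, before the elimination is complete. Fallback by halolactonisation and dehydrohalogenation: setting out from 19, iodine and NaHCO3 in MeCN at 0 °C should give, by the same 5-exo closure, the iodolactone F1. DBU in toluene should then remove H6, the acidic γ-hydrogen of the butenolide, and expel iodide from C5 (E1cB), which returns to the route at 22.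

2. Step 13. Turnover at the vinyl group on the quaternary C4 may be slow, and the cis carboxyl may chelate the ruthenium alkylidene formed at C6, so that oligomerisation outruns closure of the ten-membered ring. Fallback by Wittig macrocyclisation instead of metathesis: setting out from 17, ozonolysis of the vinyl group (O3, CH2Cl2/MeOH, −78 °C, then Me2S) should give the C5 aldehyde F2. Ph3P·HBr in MeCN should convert the lactol carbon C6 into the butenolide phosphonium bromide F3. Et3N in CH2Cl2 at high dilution should generate the stabilised ylide, whose intramolecular Wittig reaction with the C5 aldehyde forms C5=C6 and the ten-membered ring at once. This sequence replaces steps 12 to 14 and comes back to the route at 22.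

3. Step 11. The base-induced fragmentation of the endoperoxide may show poor regioselectivity, with proton loss at C6 competing with proton loss at C12. Fallback by silyl-directed photooxygenation: setting out from 15, lithiation at the less hindered α-position C12 (s-BuLi, TMEDA, THF, −78 °C) and quenching with Me3SiCl should give the C12-silylated furan F4. Any C6 isomer can be removed by chromatography at this stable stage. Singlet oxygen (O2, visible light, tetraphenylporphyrin, CH2Cl2/MeOH, −78 °C) should then convert the silicon-bearing carbon specifically into the lactone carbonyl through silyl migration to the peroxide oxygen, which returns to the route at 17.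

Further compounds
F1 | step 14 | iodolactone: 6,12-lactone with iodine on C5, anti to the lactone oxygen | CC(C)(C)[Si](C)(C)OCC1=C2[C@@H]([C@@H](I)[C@@]3(C)CC[C@H](O3)[C@](C)(O[Si](CC)(CC)CC)C[C@@H]2O[Si](CC)(CC)CC)OC1=O
F2 | step 13 | C5 aldehyde: hydroxybutenolide 17 with the vinyl group on C4 cleaved to a formyl group | O=C[C@@]1(C)CC[C@H](O1)[C@](C)(O[Si](CC)(CC)CC)C[C@H](O[Si](CC)(CC)CC)C2=C(CO[Si](C)(C)C(C)(C)C)C(=O)OC2O
F3 | step 13 | butenolide phosphonium bromide: F2 with Ph3P+ in place of the hydroxyl on C6 | O=C[C@@]1(C)CC[C@H](O1)[C@](C)(O[Si](CC)(CC)CC)C[C@H](O[Si](CC)(CC)CC)C2=C(CO[Si](C)(C)C(C)(C)C)C(=O)OC2[P+](c3ccccc3)(c3ccccc3)c3ccccc3.[Br-]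
F4 | step 11 | C12-trimethylsilyl furan: 15 with Me3Si on the furan α-carbon next to the CH2OTBS-bearing carbon | C=C[C@@]1(C)CC[C@H](O1)[C@](C)(O[Si](CC)(CC)CC)C[C@H](O[Si](CC)(CC)CC)c2coc([Si](C)(C)C)c2CO[Si](C)(C)C(C)(C)C
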